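## Analysis of the target

Gnetulin 31 is a 2,3-dihydro-1H-indene. A resorcinol ring (ring A, C3a–C4–C5–C6–C7–C7a, hydroxyls at C4 and C6) is fused to a five-membered ring whose three remaining carbons each carry one substituent. C1 carries an exocyclic E-configured 4-hydroxy-3-methoxybenzylidene group (exocyclic carbon Cα), C2 a 3,5-dihydroxyphenyl ring and C3 a 4-hydroxy-3-methoxyphenyl ring. C2 and C3 are the only stereocentres, both S, with the two aryl groups trans; the benzylidene aryl group lies on the C2 side of the double bond, away from C7–H. Five phenols must end free while two aryl methyl ethers stay, so every protecting group has to leave without touching O–CH3 and without reduction, because of the alkene. The compound is a stilbene flanked by electron-rich rings: acid can protonate C1 and trigger Friedel–Crafts capture of the Cα cation, light can scramble the alkene geometry, and base can epimerise the allylic and benzylic C2–H and C3–H or move the double bond into the ring. The difficulty is to place three different aryl-bearing carbons around a cyclopentane with absolute control, a trans diad and a defined trisubstituted alkene, and to keep them intact to the end. The route rests on ring A: its oxygens at C4 and C6 are meta, the pattern that arises when a vinylketene is joined to an oxygen-substituted alkyne, and it is annulated through C3a–C7a to a cyclopentene that can hold both stereocentres and the benzylidene beforehand.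

## Retrosynthetic reasoning

Indane numbering of 31 is used for every intermediate.

**Protecting groups (31 ⇒ 30 ⇒ 29).** Only O–benzyl and O–silyl bonds are cut. Four phenols travel as benzyl ethers from the building blocks 1, 6 and 7, because these ethers tolerate organolithium and cuprate reagents, amide bases, palladium catalysis and light. Hydrogenolysis is excluded by the alkene, so the benzyl groups leave under Lewis-acid conditions with a cation trap, after the silyl ether of 29 has been cleaved to 30. The two oxygens of ring A need no protection step: they appear as a free C4 hydroxyl and a C6 silyl ether.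

**Ring A (29 ⇒ 20 + 24).** The bonds C4–C5, C6–C7 and C3a–C4 are cut. Ring A holds no stereocentre, so building it last confines the risk of the route to a step that makes only an arene. Cutting C1–C7a or C3–C3a instead would push two stereocentres into an open chain. Diazoketone 20 has to rearrange to vinylketene 25; its ketene carbon becomes C4 with the hydroxyl, the former diazo carbon becomes C7, and the two carbons of siloxyalkyne 24 become C5 and the oxygenated C6. Cyclobutenone 26, dienylketene 27 and cyclohexadienone 28 lie on the way. The forward reaction must form 25 without disturbing the alkene geometry, combine it with 24 in one orientation, and close onto C3a.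

**Siloxyalkyne (24 ⇒ 21).** The C–O and O–Si bonds are cut: acetylene 21 is oxidised to the ynolate 23 via its lithium acetylide 22, and 23 is silylated on oxygen.

**Diazoketone (20 ⇒ 17 ⇒ 15 ⇒ 13).** The diazo group is removed to give methyl ketone 17 (diazo transfer in the forward sense). The C7a–acyl bond is cut to give dienyl triflate 15, which is coupled with an acetyl anion equivalent. The O–S bond is cut to give ketone 13. Ketone 13 is a cross-conjugated enone whose only enolisable α-carbon is C3a, so the position of the C3a=C7a double bond, and with it the site of ring fusion, is fixed by the substrate.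

**Benzylidene and C2 aryl group (13 ⇒ 11 ⇒ 5 + 6 + 7).** The C1=Cα bond is cut by aldol condensation and the C2–aryl bond by conjugate addition. Cuprate 9, made from aryl bromide 6 through aryllithium 8, adds to enone 5 anti to the C3 aryl group, which sets the trans diad by substrate control. The resulting enolate 10 is trapped by aldehyde 7 at C1 to give aldol 11, and elimination through mesylate 12 gives the E-benzylidene under the usual preference of 2-benzylidenecyclopentanones.

**First stereocentre (5 ⇒ 4 ⇒ 3 + 2 ⇒ 1).** The C3–aryl bond is cut. A desymmetrising Heck–Matsuda arylation of prochiral alkene 3 with diazonium salt 2 (from aniline 1) is the only step that needs external chirality. Oxidation of allylic alcohol 4 gives enone 5.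

## Alternatives that were turned down

**Alternative 1: one-carbon (4+1) ring closure.**
- Disconnection: C1–C2 and C2–C3, so that C2 and its resorcinyl ring arrive as a single carbon.
- Forward key step: the ylide from sulfonium salt A3 adds in a 1,6-sense to the exocyclic carbon (C3) of p-quinone methide A2; the ketone enolate at C1 then displaces the sulfide from C2 and closes the five-membered ring to the all-trans aroyl indane A1.
- For: it is highly convergent, ring A is bought and not built, and no diazo compound or light is needed. In step count to the indane skeleton it is stronger than the chosen route.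
- Against: A2 is a quinone methide without flanking bulky groups and would have to be made and intercepted in situ. Absolute control would need a chiral sulfur substituent or catalyst acting on such an acceptor, which is not secure. A1 has the wrong group at C1: the ketone must be reduced and the carbinol dehydrated toward C1, an ionisation beside two electron-rich rings where Friedel–Crafts capture and E/Z mixtures threaten. The free phenol of A1 also has to be carried or re-protected.
- Comparison: the chosen route is longer before its key step, but it sets the absolute configuration by a known desymmetrisation and the alkene geometry at an enone, before the risky step and without a cation at Cα.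

**Alternative 2: reductive alkyne Heck closure.**
- Disconnection: C1–C7a, the aryl–alkene bond.
- Forward key step: zerovalent palladium inserts into the C7a–Br bond of alkynyl aryl bromide A5, syn-carbopalladation of the alkyne in a 5-exo-dig sense forms C1–C7a, and a hydride donor replaces palladium on Cα with retention to give pentabenzyl ether A4.
- For: the benzylidene geometry follows from syn addition. On this point it is stronger than the chosen route, whose alkene is set thermodynamically and must then survive a photochemical step. A4 is one deprotection from the target, and ring A is a purchased arene.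
- Against: A5 holds both stereocentres in an open chain with no ring to enforce the relative configuration. Its C2–H is propargylic and benzylic, so propargyl–allenyl isomerisation and epimerisation threaten under basic Heck conditions. The C–Br bond is flanked by a bulky diarylalkyl group, which slows oxidative addition.
- Comparison: the chosen route gives up the mechanistic guarantee of geometry. In exchange it sets the trans diad on a cyclopentenone template by well-precedented substrate control.

**Alternative 3: Wolff ring contraction.**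
- Disconnection: C1–C2, by contraction of a six-membered ring.
- Forward key step: photolysis of diazotetralone A7 makes the future C2 shift to the carbene carbon; the ring-contracted ketene is captured by an alcohol as methyl ester A6.
- For: this ring contraction is dependable, ring A is bought, and the diazo group of A7 comes from a simple diazo transfer to a doubly activated methylene. That is easier than the detrifluoroacetylative protocol of the chosen route.
- Against: A7 needs its own enantioselective synthesis of a trans-diaryl tetralone with an epimerisable α-aryl ketone. A6 creates a C1 stereocentre only to destroy it. Turning the ester into the E-benzylidene takes reduction, aryl addition and dehydration, with the same Cα cation problem as Alternative 1 and competition from the endocyclic indene.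
- Comparison: both routes use a Wolff rearrangement. In the chosen route it leads directly to the finished carbon skeleton with the alkene already in place, so no functional-group changes at C1 follow the key step.

Key step: step 10

Remarks on the chemistry:
- Assumption: the sense of induction in step 2 is fixed by the ligand antipode; the antipode that gives (1R,4S)-4 is used.
- (Triisopropylsilyloxy)ethyne 24 is not taken as purchasable and is made in step 9.

## Steps

Step 1
Reactants: 1 4-(benzyloxy)-3-methoxyaniline
Product: 2 4-(benzyloxy)-3-methoxybenzenediazonium tetrafluoroborate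
Conditions: NaNO2, 48% aq. HBF4, H2O, 0 °C; filter, wash with cold Et2O
Reagents that add atoms: sodium nitrite, [Na+].[O-]N=O; tetrafluoroboric acid, [H+].F[B-](F)(F)F
Why: Diazotisation of an electron-rich aniline; the tetrafluoroborate precipitates and is stable enough to be filtered and stored cold, and the benzyl and methyl ethers are inert to cold aqueous acid.

Step 2
Reactants: 3 cyclopent-3-en-1-ol; 2 4-(benzyloxy)-3-methoxybenzenediazonium tetrafluoroborate
Product: 4 (1R,4S)-4-[4-(benzyloxy)-3-methoxyphenyl]cyclopent-2-en-1-ol (cis)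
Conditions: Pd(O2CCF3)2 (5 mol %), 4-tert-butyl-2-[5-(trifluoromethyl)pyridin-2-yl]-4,5-dihydrooxazole (6 mol %, antipode giving (1R,4S)-4), ZnCO3 (0.5 equiv), MeOH, 40 °C
Reagents that add atoms: none
Why: Enantioselective Heck–Matsuda desymmetrisation: the cationic aryl–palladium species from 2 adds to one enantiotopic alkene carbon of prochiral 3 on the hydroxyl-bearing face, and syn β-hydride elimination away from the new benzylic carbon leaves the allylic alcohol; the chiral N,N ligand selects the alkene carbon and sets C4 (S), while the hydroxyl directs the cis relationship.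

Step 3
Reactants: 4 (1R,4S)-4-[4-(benzyloxy)-3-methoxyphenyl]cyclopent-2-en-1-ol
Product: 5 (4S)-4-[4-(benzyloxy)-3-methoxyphenyl]cyclopent-2-en-1-one
Conditions: activated MnO2 (excess), CH2Cl2, 20 °C
Reagents that add atoms: none
Why: Allylic alcohol oxidation on MnO2 under neutral heterogeneous conditions; no base is present, so the allylic and benzylic γ-stereocentre is not enolised, and the carbinol centre is erased.

Step 4
Reactants: 5 (4S)-4-[4-(benzyloxy)-3-methoxyphenyl]cyclopent-2-en-1-one; 6 1-bromo-3,5-bis(benzyloxy)benzene; 7 4-(benzyloxy)-3-methoxybenzaldehyde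
Product: 11 (2R,3R,4S)-2-{[4-(benzyloxy)-3-methoxyphenyl](hydroxy)methyl}-4-[4-(benzyloxy)-3-methoxyphenyl]-3-[3,5-bis(benzyloxy)phenyl]cyclopentan-1-one (both carbinol epimers), via aryllithium 8 (not isolated), via lithium diarylcuprate 9 (not isolated), via lithium enolate 10 (not isolated)
Conditions: 6 (2.2 equiv), n-BuLi (2.2 equiv), THF, −78 °C; CuI (1.1 equiv), −78 → −40 °C; 5, −78 °C; then 7 (1.5 equiv), −78 → −40 °C; aq. NH4Cl
Reagents that add atoms: none
Why: Tandem cuprate conjugate addition–aldol (three-component coupling): bromine–lithium exchange and CuI give Gilman reagent 9, which transfers one aryl group to the β-carbon of 5 anti to the existing aryl group (substrate control, trans); the regiodefined enolate 10 adds to aldehyde 7 anti to the new aryl group, and the unselective carbinol centre is removed in step 5.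

Step 5
Reactants: 11 aldol adduct (both carbinol epimers)
Product: 13 (2E,3S,4S)-2-[4-(benzyloxy)-3-methoxybenzylidene]-4-[4-(benzyloxy)-3-methoxyphenyl]-3-[3,5-bis(benzyloxy)phenyl]cyclopentan-1-one, via mesylate 12 (not isolated)
Conditions: MsCl, Et3N, CH2Cl2, 0 °C; then DBU, 0 → 20 °C
Reagents that add atoms: none
Why: Mesylation and E1cB elimination of a β-hydroxy ketone; both carbinol epimers converge on the E-benzylidene ketone (aryl anti to the carbonyl), the preferred geometry of 2-benzylidenecyclopentanones, and the two ring stereocentres are not α to the carbonyl and stay untouched.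

Step 6
Reactants: 13 (2E,3S,4S)-benzylidene ketone
Product: 15 (3R,4S,5E)-5-[4-(benzyloxy)-3-methoxybenzylidene]-3-[4-(benzyloxy)-3-methoxyphenyl]-4-[3,5-bis(benzyloxy)phenyl]cyclopent-1-en-1-yl trifluoromethanesulfonate, via potassium dienolate 14 (not isolated)
Conditions: KN(SiMe3)2 (1.1 equiv), THF, −78 °C; then N-(5-chloropyridin-2-yl)bis(trifluoromethanesulfonimide), −78 °C
Reagents that add atoms: N-(5-chloropyridin-2-yl)bis(trifluoromethanesulfonimide) (Comins' reagent), O=S(=O)(N(c1ccc(Cl)cn1)S(=O)(=O)C(F)(F)F)C(F)(F)F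
Why: Kinetic enolisation of the cross-conjugated enone can occur only at the α′-methylene, since the other α-carbon is the benzylidene carbon, so dienolate 14 and the later C3a=C7a double bond are regiodefined; O-triflation of the enolate at −78 °C is standard enol triflate formation.

Step 7
Reactants: 15 dienyl triflate
Product: 17 1-{(3S,4S,5E)-5-[4-(benzyloxy)-3-methoxybenzylidene]-3-[4-(benzyloxy)-3-methoxyphenyl]-4-[3,5-bis(benzyloxy)phenyl]cyclopent-1-en-1-yl}ethan-1-one, via 1-ethoxyvinyl triene 16 (not isolated)
Conditions: tributyl(1-ethoxyvinyl)stannane, Pd(PPh3)4 (5 mol %), LiCl (3 equiv), 1,4-dioxane, 90 °C; then 1 M HCl, THF, 20 °C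
Reagents that add atoms: tributyl(1-ethoxyvinyl)stannane, CCCC[Sn](CCCC)(CCCC)C(=C)OCC; water, O
Why: Stille coupling of an alkenyl triflate with an acetyl anion equivalent (oxidative addition to zerovalent palladium, LiCl-assisted transmetalation, reductive elimination), then mild hydrolysis of enol ether 16; the enol ether is protonated far faster than the styrenic alkene, so geometry and stereocentres are kept.

Step 8
Reactants: 17 methyl ketone
Product: 20 2-diazo-1-{(3S,4S,5E)-5-[4-(benzyloxy)-3-methoxybenzylidene]-3-[4-(benzyloxy)-3-methoxyphenyl]-4-[3,5-bis(benzyloxy)phenyl]cyclopent-1-en-1-yl}ethan-1-one, via lithium enolate 18 (not isolated), via trifluoroacetyl diketone 19 (not isolated)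
Conditions: LiN(SiMe3)2 (1.1 equiv), THF, −78 °C; CF3CO2CH2CF3, −78 °C; aq. HCl work-up; then MsN3, Et3N, H2O (1 equiv), MeCN, 20 °C
Reagents that add atoms: methanesulfonyl azide, CS(=O)(=O)N=[N+]=[N-]
Why: Detrifluoroacetylative diazo transfer (Danheiser protocol): kinetic deprotonation of the methyl group and trifluoroacetylation give the activated diketone 19, which takes the diazo group from the sulfonyl azide and loses the trifluoroacetyl group; the method was devised for α,β-unsaturated methyl ketones and avoids acid chlorides and diazomethane.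

Step 9
Reactants: 21 acetylene
Product: 24 (triisopropylsilyloxy)ethyne, via lithium acetylide 22 (not isolated), via lithium ethynolate 23 (not isolated)
Conditions: 21 (excess), n-BuLi, THF, −78 °C; t-BuOOLi (from t-BuOOH and n-BuLi, THF, −78 °C), −78 → −20 °C; i-Pr3SiOTf, −78 °C; distil
Reagents that add atoms: tert-butyl hydroperoxide, CC(C)(C)OO; triisopropylsilyl trifluoromethanesulfonate, CC(C)[Si](OS(=O)(=O)C(F)(F)F)(C(C)C)C(C)C
Why: Oxidation of a lithium acetylide by lithium tert-butyl peroxide gives the ynolate (Julia ynolate synthesis), and a bulky silyl triflate silylates it on oxygen, the usual entry to triisopropylsilyl ynol ethers; the product is distillable and is used in excess in step 10.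

Step 10
Reactants: 20 diazoketone; 24 (triisopropylsilyloxy)ethyne
Product: 29 (1E,2S,3S)-1-[4-(benzyloxy)-3-methoxybenzylidene]-3-[4-(benzyloxy)-3-methoxyphenyl]-2-[3,5-bis(benzyloxy)phenyl]-6-[(triisopropylsilyl)oxy]-2,3-dihydro-1H-inden-4-ol, via vinylketene 25 (not isolated), via cyclobutenone 26 (not isolated), via dienylketene 27 (not isolated), via cyclohexadienone 28 (not isolated)
Conditions: 24 (3 equiv), degassed ClCH2CH2Cl (0.02 M), 450 nm LEDs, 20 °C; then dark, 80 °C
Reagents that add atoms: none
Why: Irradiation at 450 nm excites only the weak long-wavelength band of the diazo ketone, which loses N2 with 1,2-shift of the cyclopentenyl carbon C7a (Wolff rearrangement) to give vinylketene 25. Its electrophilic ketene carbon is attacked by the unsubstituted, nucleophilic carbon of siloxyalkyne 24, and the (2+2) cycloadduct 26 forms in one orientation (bonds C4–C5 and C6–C7). Warming opens 26 by reversible 4π-electrocyclic cleavage to dienylketene 27, whose 3E isomer closes ring A by thermal 6π-electrocyclisation between the ketene carbon and C3a (bond C3a–C4); cyclohexadienone 28 then tautomerises irreversibly to phenol 29. The closest known reaction type is the Danheiser benzannulation in its photo-Wolff form with a silyl ynol ether. No stereocentre is created: C2 and C3 keep all four bonds throughout, and C3a only gives up its hydrogen on aromatisation. The step needs regioselectivity, secured by the polarity match of ketene and ynol ether that puts the silyloxy group at C6 meta to the C4 hydroxyl, and selectivity for the ring alkene C3a=C7a over the benzylidene, secured because only the ring alkene is linearly conjugated with the ketene while the exocyclic alkene is cross-conjugated and cannot enter the 6π array. The E geometry is protected by light that the stilbene-type chromophores of 27 to 29 do not absorb and by the absence of acid and base. Excess 24 and high dilution keep 25 from dimerising or acylating the product phenol.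

Step 11
Reactants: 29 silyl ether phenol
Product: 30 (1E,2S,3S)-1-[4-(benzyloxy)-3-methoxybenzylidene]-3-[4-(benzyloxy)-3-methoxyphenyl]-2-[3,5-bis(benzyloxy)phenyl]-2,3-dihydro-1H-indene-4,6-diol
Conditions: Bu4NF (1.1 equiv), AcOH (1.1 equiv), THF, 0 °C
Reagents that add atoms: none
Why: Fluoride cleavage of an aryl silyl ether; buffering with acetic acid keeps the resorcinol from standing as an oxidisable phenoxide, and the benzyl ethers and the alkene are inert.

Step 12
Reactants: 30 tetrabenzyl ether
Product: 31 gnetulin, (1E,2S,3S)-2-(3,5-dihydroxyphenyl)-1-(4-hydroxy-3-methoxybenzylidene)-3-(4-hydroxy-3-methoxyphenyl)-2,3-dihydro-1H-indene-4,6-diol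
Conditions: BCl3 (10 equiv), pentamethylbenzene (15 equiv), CH2Cl2, −78 °C; quench MeOH/CHCl3 at −78 °C, then aq. NaHCO3
Reagents that add atoms: none
Why: Lewis-acid debenzylation with a non-basic cation scavenger: benzyl cations are trapped before they can alkylate the resorcinol rings or the alkene, aryl methyl ethers are not cleaved at −78 °C, no reduction is involved so the exocyclic alkene survives, and the cold quench avoids acid-induced cyclisation of the product.

## Compound list

1 | 4-(benzyloxy)-3-methoxyaniline | COc1cc(N)ccc1OCc1ccccc1 | starting material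
2 | 4-(benzyloxy)-3-methoxybenzenediazonium tetrafluoroborate | COc1cc([N+]#N)ccc1OCc1ccccc1.F[B-](F)(F)F | intermediate
3 | cyclopent-3-en-1-ol | OC1CC=CC1 | starting material
4 | (1R,4S)-4-[4-(benzyloxy)-3-methoxyphenyl]cyclopent-2-en-1-ol (cis) | O[C@@H]1C[C@H](c2ccc(OCc3ccccc3)c(OC)c2)C=C1 | intermediate
5 | (4S)-4-[4-(benzyloxy)-3-methoxyphenyl]cyclopent-2-en-1-one | O=C1C[C@H](c2ccc(OCc3ccccc3)c(OC)c2)C=C1 | intermediate
6 | 1-bromo-3,5-bis(benzyloxy)benzene | Brc1cc(OCc2ccccc2)cc(OCc2ccccc2)c1 | starting material
7 | 4-(benzyloxy)-3-methoxybenzaldehyde | COc1cc(C=O)ccc1OCc1ccccc1 | starting material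
8 | [3,5-bis(benzyloxy)phenyl]lithium | [Li]c1cc(OCc2ccccc2)cc(OCc2ccccc2)c1 | intermediate (not isolated)
9 | lithium bis[3,5-bis(benzyloxy)phenyl]cuprate | [Li+].[Cu-](c1cc(OCc2ccccc2)cc(OCc2ccccc2)c1)c1cc(OCc2ccccc2)cc(OCc2ccccc2)c1 | intermediate (not isolated)
10 | lithium (3R,4S)-4-[4-(benzyloxy)-3-methoxyphenyl]-3-[3,5-bis(benzyloxy)phenyl]cyclopent-1-en-1-olate | [Li+].[O-]C1=C[C@H](c2cc(OCc3ccccc3)cc(OCc3ccccc3)c2)[C@@H](c2ccc(OCc3ccccc3)c(OC)c2)C1 | intermediate (not isolated)
11 | (2R,3R,4S)-2-{[4-(benzyloxy)-3-methoxyphenyl](hydroxy)methyl}-4-[4-(benzyloxy)-3-methoxyphenyl]-3-[3,5-bis(benzyloxy)phenyl]cyclopentan-1-one, both carbinol epimers | O=C1C[C@H](c2ccc(OCc3ccccc3)c(OC)c2)[C@@H](c2cc(OCc3ccccc3)cc(OCc3ccccc3)c2)[C@@H]1C(O)c1ccc(OCc2ccccc2)c(OC)c1 | intermediate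
12 | methanesulfonate of 11 | O=C1C[C@H](c2ccc(OCc3ccccc3)c(OC)c2)[C@@H](c2cc(OCc3ccccc3)cc(OCc3ccccc3)c2)[C@@H]1C(OS(C)(=O)=O)c1ccc(OCc2ccccc2)c(OC)c1 | intermediate (not isolated)
13 | (2E,3S,4S)-2-[4-(benzyloxy)-3-methoxybenzylidene]-4-[4-(benzyloxy)-3-methoxyphenyl]-3-[3,5-bis(benzyloxy)phenyl]cyclopentan-1-one | COc1cc(/C=C2/C(=O)C[C@H](c3ccc(OCc4ccccc4)c(OC)c3)[C@H]2c2cc(OCc3ccccc3)cc(OCc3ccccc3)c2)ccc1OCc1ccccc1 | intermediate
14 | potassium (3R,4S,5E)-5-[4-(benzyloxy)-3-methoxybenzylidene]-3-[4-(benzyloxy)-3-methoxyphenyl]-4-[3,5-bis(benzyloxy)phenyl]cyclopent-1-en-1-olate | [K+].COc1cc(/C=C2/C([O-])=C[C@H](c3ccc(OCc4ccccc4)c(OC)c3)[C@H]2c2cc(OCc3ccccc3)cc(OCc3ccccc3)c2)ccc1OCc1ccccc1 | intermediate (not isolated)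
15 | (3R,4S,5E)-5-[4-(benzyloxy)-3-methoxybenzylidene]-3-[4-(benzyloxy)-3-methoxyphenyl]-4-[3,5-bis(benzyloxy)phenyl]cyclopent-1-en-1-yl trifluoromethanesulfonate | COc1cc(/C=C2/C(OS(=O)(=O)C(F)(F)F)=C[C@H](c3ccc(OCc4ccccc4)c(OC)c3)[C@H]2c2cc(OCc3ccccc3)cc(OCc3ccccc3)c2)ccc1OCc1ccccc1 | intermediate
16 | (3S,4S,5E)-1-(1-ethoxyvinyl)-5-[4-(benzyloxy)-3-methoxybenzylidene]-3-[4-(benzyloxy)-3-methoxyphenyl]-4-[3,5-bis(benzyloxy)phenyl]cyclopent-1-ene | COc1cc(/C=C2/C(C(=C)OCC)=C[C@H](c3ccc(OCc4ccccc4)c(OC)c3)[C@H]2c2cc(OCc3ccccc3)cc(OCc3ccccc3)c2)ccc1OCc1ccccc1 | intermediate (not isolated)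
17 | 1-{(3S,4S,5E)-5-[4-(benzyloxy)-3-methoxybenzylidene]-3-[4-(benzyloxy)-3-methoxyphenyl]-4-[3,5-bis(benzyloxy)phenyl]cyclopent-1-en-1-yl}ethan-1-one | COc1cc(/C=C2/C(C(C)=O)=C[C@H](c3ccc(OCc4ccccc4)c(OC)c3)[C@H]2c2cc(OCc3ccccc3)cc(OCc3ccccc3)c2)ccc1OCc1ccccc1 | intermediate
18 | lithium enolate of 17 (methyl side) | [Li+].COc1cc(/C=C2/C(C(=C)[O-])=C[C@H](c3ccc(OCc4ccccc4)c(OC)c3)[C@H]2c2cc(OCc3ccccc3)cc(OCc3ccccc3)c2)ccc1OCc1ccccc1 | intermediate (not isolated)
19 | 4,4,4-trifluoro-1-{(3S,4S,5E)-5-[4-(benzyloxy)-3-methoxybenzylidene]-3-[4-(benzyloxy)-3-methoxyphenyl]-4-[3,5-bis(benzyloxy)phenyl]cyclopent-1-en-1-yl}butane-1,3-dione | COc1cc(/C=C2/C(C(=O)CC(=O)C(F)(F)F)=C[C@H](c3ccc(OCc4ccccc4)c(OC)c3)[C@H]2c2cc(OCc3ccccc3)cc(OCc3ccccc3)c2)ccc1OCc1ccccc1 | intermediate (not isolated)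
20 | 2-diazo-1-{(3S,4S,5E)-5-[4-(benzyloxy)-3-methoxybenzylidene]-3-[4-(benzyloxy)-3-methoxyphenyl]-4-[3,5-bis(benzyloxy)phenyl]cyclopent-1-en-1-yl}ethan-1-one | COc1cc(/C=C2/C(C(=O)C=[N+]=[N-])=C[C@H](c3ccc(OCc4ccccc4)c(OC)c3)[C@H]2c2cc(OCc3ccccc3)cc(OCc3ccccc3)c2)ccc1OCc1ccccc1 | intermediate
21 | acetylene (ethyne) | C#C | starting material
22 | lithium acetylide | [Li]C#C | intermediate (not isolated)
23 | lithium ethynolate | [Li+].[O-]C#C | intermediate (not isolated)
24 | (triisopropylsilyloxy)ethyne | C#CO[Si](C(C)C)(C(C)C)C(C)C | intermediate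
25 | 2-{(3S,4S,5E)-5-[4-(benzyloxy)-3-methoxybenzylidene]-3-[4-(benzyloxy)-3-methoxyphenyl]-4-[3,5-bis(benzyloxy)phenyl]cyclopent-1-en-1-yl}ethen-1-one (vinylketene) | COc1cc(/C=C2/C(C=C=O)=C[C@H](c3ccc(OCc4ccccc4)c(OC)c3)[C@H]2c2cc(OCc3ccccc3)cc(OCc3ccccc3)c2)ccc1OCc1ccccc1 | intermediate (not isolated)
26 | 4-{(3S,4S,5E)-cyclopentenyl unit as in 25}-3-[(triisopropylsilyl)oxy]cyclobut-2-en-1-one, both epimers at the ring CH | COc1cc(/C=C2/C(C3C(=O)C=C3O[Si](C(C)C)(C(C)C)C(C)C)=C[C@H](c3ccc(OCc4ccccc4)c(OC)c3)[C@H]2c2cc(OCc3ccccc3)cc(OCc3ccccc3)c2)ccc1OCc1ccccc1 | intermediate (not isolated)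
27 | (3E)-4-{(3S,4S,5E)-cyclopentenyl unit as in 25}-3-[(triisopropylsilyl)oxy]buta-1,3-dien-1-one (dienylketene) | COc1cc(/C=C2/C(/C=C(\C=C=O)O[Si](C(C)C)(C(C)C)C(C)C)=C[C@H](c3ccc(OCc4ccccc4)c(OC)c3)[C@H]2c2cc(OCc3ccccc3)cc(OCc3ccccc3)c2)ccc1OCc1ccccc1 | intermediate (not isolated)
28 | (1E,2S,3R)-1-[4-(benzyloxy)-3-methoxybenzylidene]-3-[4-(benzyloxy)-3-methoxyphenyl]-2-[3,5-bis(benzyloxy)phenyl]-6-[(triisopropylsilyl)oxy]-1,2,3,3a-tetrahydro-4H-inden-4-one (keto tautomer of 29, C3a unassigned) | COc1cc(/C=C2/C3=CC(O[Si](C(C)C)(C(C)C)C(C)C)=CC(=O)C3[C@H](c3ccc(OCc4ccccc4)c(OC)c3)[C@H]2c2cc(OCc3ccccc3)cc(OCc3ccccc3)c2)ccc1OCc1ccccc1 | intermediate (not isolated)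
29 | (1E,2S,3S)-1-[4-(benzyloxy)-3-methoxybenzylidene]-3-[4-(benzyloxy)-3-methoxyphenyl]-2-[3,5-bis(benzyloxy)phenyl]-6-[(triisopropylsilyl)oxy]-2,3-dihydro-1H-inden-4-ol | COc1cc(/C=C2/c3cc(O[Si](C(C)C)(C(C)C)C(C)C)cc(O)c3[C@H](c3ccc(OCc4ccccc4)c(OC)c3)[C@H]2c2cc(OCc3ccccc3)cc(OCc3ccccc3)c2)ccc1OCc1ccccc1 | intermediate
30 | (1E,2S,3S)-1-[4-(benzyloxy)-3-methoxybenzylidene]-3-[4-(benzyloxy)-3-methoxyphenyl]-2-[3,5-bis(benzyloxy)phenyl]-2,3-dihydro-1H-indene-4,6-diol | COc1cc(/C=C2/c3cc(O)cc(O)c3[C@H](c3ccc(OCc4ccccc4)c(OC)c3)[C@H]2c2cc(OCc3ccccc3)cc(OCc3ccccc3)c2)ccc1OCc1ccccc1 | intermediate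
31 | gnetulin, (1E,2S,3S)-2-(3,5-dihydroxyphenyl)-1-(4-hydroxy-3-methoxybenzylidene)-3-(4-hydroxy-3-methoxyphenyl)-2,3-dihydro-1H-indene-4,6-diol | COc1cc(/C=C2/c3cc(O)cc(O)c3[C@H](c3ccc(O)c(OC)c3)[C@H]2c2cc(O)cc(O)c2)ccc1O | target

## Step count and least certain steps

Total: 12 steps. Longest linear sequence: 11 steps (steps 1 to 8 and 10 to 12, from 1); step 9 is a one-step branch.

**Step 10 (key step).**
- Risk: light-driven E/Z isomerisation or other excited-state chemistry of the cross-conjugated diazo dienone may compete with the Wolff rearrangement.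
- Risk: the vinylketene may be lost to dimerisation or to acylation of the product phenol before it meets the alkyne.
- Risk: the thermal stage may stall at the cyclobutenone if ring opening is slow.
- Fallback (sets out from 13, returns at 29): the vinylketene is made without light and without a diazo compound. Peterson olefination of 13 with the lithium enolate of ethyl (trimethylsilyl)acetate gives the ethyl cyclopentylideneacetate F1. Hydrolysis with LiOH gives the acid F2. Its acid chloride ((COCl)2) is dehydrochlorinated at the γ-methylene (C3a) by Et3N in the presence of 24 at 80 °C in the dark, which gives 25 and lets the same cascade run to 29.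

**Step 9.**
- Risk: monolithium acetylide may disproportionate on warming before it is oxidised.
- Risk: silylation of the unhindered parent ynolate may occur on carbon instead of oxygen.
- Risk: the volatile product may be lost on isolation.
- Fallback (sets out from 20, returns at 29): the same oxidation and silylation applied to ethynyltrimethylsilane, whose lithium acetylide is stable, gives trimethyl{[(triisopropylsilyl)oxy]ethynyl}silane F3. Benzannulation of 20 with F3 gives the C5-trimethylsilyl phenol F4. Ipso-protodesilylation at the doubly oxygen-activated C5 (CF3CO2H, CH2Cl2, 0 °C) returns 29.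

**Step 8.**
- Risk: deprotonation at the γ-position (the allylic and benzylic C3–H) may compete with deprotonation of the methyl group, leading to epimerisation or double-bond migration.
- Risk: trifluoroacetylation may be incomplete.
- Fallback (sets out from 15, returns at 20): hydroxycarbonylation of 15 (Pd(OAc)2, 1,1′-bis(diphenylphosphino)ferrocene, CO, KOAc, aqueous DMF) gives the dienoic acid F5. Activation as the mixed anhydride (isobutyl chloroformate, N-methylmorpholine) and acylation of diazomethane give 20 without any enolate.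

**Step 4.**
- Risk: trapping of the enolate by the aldehyde may be incomplete, so that simple protonation wins.
- Risk: retro-aldol cleavage on warming, or 1,2-addition of residual aryllithium to the enone or the aldehyde.
- Fallback (sets out from 5 and 9, returns at 11): the conjugate addition is run with Me3SiCl so that the enolate is captured as the silyl enol ether F6. F6 is isolated and combined with 7 in a TiCl4-mediated Mukaiyama aldol addition to give 11.

**Step 2.**
- Risk: enantioselectivity may be insufficient with this electron-rich diazonium salt.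
- Risk: palladium hydride re-addition may move the alkene and give the saturated ketone.
- Fallback (sets out from 2 and 3, returns at 4): ligand-free Heck–Matsuda arylation (Pd(OAc)2, MeOH) gives racemic cis-4. Lipase-mediated acylation (Burkholderia cepacia lipase, vinyl acetate) separates the enantiomers. Written for the case in which the (1R,4S)-alcohol is acylated, the acetate F7 is isolated and methanolysed (K2CO3, MeOH) to 4; if the enzyme prefers the antipode, the unreacted alcohol is 4 itself.

## Further compounds

F1 | step 10 | ethyl 2-{(2E,3S,4S)-2-[4-(benzyloxy)-3-methoxybenzylidene]-4-[4-(benzyloxy)-3-methoxyphenyl]-3-[3,5-bis(benzyloxy)phenyl]cyclopentylidene}acetate (either geometry at the new double bond) | COc1cc(/C=C2/C(=CC(=O)OCC)C[C@H](c3ccc(OCc4ccccc4)c(OC)c3)[C@H]2c2cc(OCc3ccccc3)cc(OCc3ccccc3)c2)ccc1OCc1ccccc1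
F2 | step 10 | 2-{(2E,3S,4S)-2-[4-(benzyloxy)-3-methoxybenzylidene]-4-[4-(benzyloxy)-3-methoxyphenyl]-3-[3,5-bis(benzyloxy)phenyl]cyclopentylidene}acetic acid | COc1cc(/C=C2/C(=CC(=O)O)C[C@H](c3ccc(OCc4ccccc4)c(OC)c3)[C@H]2c2cc(OCc3ccccc3)cc(OCc3ccccc3)c2)ccc1OCc1ccccc1
F3 | step 9 | trimethyl{[(triisopropylsilyl)oxy]ethynyl}silane | C[Si](C)(C)C#CO[Si](C(C)C)(C(C)C)C(C)C
F4 | step 9 | (1E,2S,3S)-1-[4-(benzyloxy)-3-methoxybenzylidene]-3-[4-(benzyloxy)-3-methoxyphenyl]-2-[3,5-bis(benzyloxy)phenyl]-6-[(triisopropylsilyl)oxy]-5-(trimethylsilyl)-2,3-dihydro-1H-inden-4-ol | COc1cc(/C=C2/c3cc(O[Si](C(C)C)(C(C)C)C(C)C)c([Si](C)(C)C)c(O)c3[C@H](c3ccc(OCc4ccccc4)c(OC)c3)[C@H]2c2cc(OCc3ccccc3)cc(OCc3ccccc3)c2)ccc1OCc1ccccc1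
F5 | step 8 | (3S,4S,5E)-5-[4-(benzyloxy)-3-methoxybenzylidene]-3-[4-(benzyloxy)-3-methoxyphenyl]-4-[3,5-bis(benzyloxy)phenyl]cyclopent-1-ene-1-carboxylic acid | COc1cc(/C=C2/C(C(=O)O)=C[C@H](c3ccc(OCc4ccccc4)c(OC)c3)[C@H]2c2cc(OCc3ccccc3)cc(OCc3ccccc3)c2)ccc1OCc1ccccc1
F6 | step 4 | {[(3R,4S)-4-[4-(benzyloxy)-3-methoxyphenyl]-3-[3,5-bis(benzyloxy)phenyl]cyclopent-1-en-1-yl]oxy}trimethylsilane | C[Si](C)(C)OC1=C[C@H](c2cc(OCc3ccccc3)cc(OCc3ccccc3)c2)[C@@H](c2ccc(OCc3ccccc3)c(OC)c2)C1
F7 | step 2 | (1R,4S)-4-[4-(benzyloxy)-3-methoxyphenyl]cyclopent-2-en-1-yl acetate | CC(=O)O[C@@H]1C[C@H](c2ccc(OCc3ccccc3)c(OC)c2)C=C1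
A1 | alternative 1 | all-trans 1-aroyl-2,3-diarylindane with one free phenol | O=C(c1ccc(OCc2ccccc2)c(OC)c1)[C@@H]1c2cc(OCc3ccccc3)cc(OCc3ccccc3)c2[C@H](c2ccc(O)c(OC)c2)[C@H]1c1cc(OCc2ccccc2)cc(OCc2ccccc2)c1
A2 | alternative 1 | 4-({2,4-bis(benzyloxy)-6-[2-(4-(benzyloxy)-3-methoxyphenyl)-2-oxoethyl]phenyl}methylidene)-2-methoxycyclohexa-2,5-dien-1-one (p-quinone methide) | COC1=CC(=Cc2c(OCc3ccccc3)cc(OCc3ccccc3)cc2CC(=O)c2ccc(OCc3ccccc3)c(OC)c2)C=CC1=O
A3 | alternative 1 | [3,5-bis(benzyloxy)benzyl]dimethylsulfonium bromide | C[S+](C)Cc1cc(OCc2ccccc2)cc(OCc2ccccc2)c1.[Br-]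
A4 | alternative 2 | pentabenzyl gnetulin | COc1cc(/C=C2/c3cc(OCc4ccccc4)cc(OCc4ccccc4)c3[C@H](c3ccc(OCc4ccccc4)c(OC)c3)[C@H]2c2cc(OCc3ccccc3)cc(OCc3ccccc3)c2)ccc1OCc1ccccc1
A5 | alternative 2 | alkynyl aryl bromide: 1,5-bis(benzyloxy)-3-bromo-2-{1-[4-(benzyloxy)-3-methoxyphenyl]-4-[4-(benzyloxy)-3-methoxyphenyl]-2-[3,5-bis(benzyloxy)phenyl]but-3-yn-1-yl}benzene, configured as in the target | Brc1cc(OCc2ccccc2)cc(OCc2ccccc2)c1[C@H](c1ccc(OCc2ccccc2)c(OC)c1)[C@H](C#Cc1ccc(OCc2ccccc2)c(OC)c1)c1cc(OCc2ccccc2)cc(OCc2ccccc2)c1
A6 | alternative 3 | methyl 2,3-diarylindane-1-carboxylate, all-trans | COC(=O)[C@@H]1c2cc(OCc3ccccc3)cc(OCc3ccccc3)c2[C@H](c2ccc(OCc3ccccc3)c(OC)c2)[C@H]1c1cc(OCc2ccccc2)cc(OCc2ccccc2)c1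
A7 | alternative 3 | trans-5,7-bis(benzyloxy)-4-[4-(benzyloxy)-3-methoxyphenyl]-3-[3,5-bis(benzyloxy)phenyl]-1-diazo-3,4-dihydronaphthalen-2(1H)-one | [N-]=[N+]=C1C(=O)[C@H](c2cc(OCc3ccccc3)cc(OCc3ccccc3)c2)[C@@H](c2ccc(OCc3ccccc3)c(OC)c2)c2c(OCc3ccccc3)cc(OCc3ccccc3)cc21
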